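The C40 polyene is cut at C11=C12 and C11'=C12' (carotenoid numbering, primes for the monohydroxy ring) into the C10 trienedial and two C15 phosphonium salts. Everything rests on the C6'–C1'(CH3)2–C2' triad of the monohydroxy ring, which maps onto 2,2-dimethylcyclopentane-1,3-dione: a ketoreductase desymmetrises it (C2'), and the six-membered ring C1'–C6' is then made by ring expansion. In one operation a diazoethane homologation of (3R)-2,2-dimethyl-3-(triethylsilyloxy)cyclopentanone inserts C5' with its methyl between C6' and C4'; quaternary C1' directs the migration and the later enolisation. The enantiomeric hydroxy ketone, carrying a temporary acetal tether, serves the dihydroxy ring.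

Key step: step 3

Remark: the target is read as all-E (2R,3S,2'R)-β,β-carotene-2,3,2'-triol with a cis-2,3-diol; unprimed locants refer to the dihydroxy ring, primed ones to the monohydroxy ring. Compounds 5 and 20 are carried as epimer mixtures at the methyl-bearing α-carbon and compounds 17–24 as epimer mixtures at the acetal carbon; both centers are destroyed later. Enantiocomplementary ketoreductases for dione 1 are assumed to be found in commercial enzyme panels.

Step 1
Reactants: 1 2,2-dimethylcyclopentane-1,3-dione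
Product: 2 (3R)-3-hydroxy-2,2-dimethylcyclopentan-1-one
Conditions: (R)-selective ketoreductase, NADP+ (cat.), iPrOH, phosphate buffer pH 7, 30 °C
Reagents that add atoms: none
Why: NADPH-dependent ketoreductases (alcohol dehydrogenase class) reduce one of the two carbonyl groups of 2,2-disubstituted cyclopentane-1,3-diones and stop at the hydroxy ketone, so an (R)-selective enzyme should set C2' by enzymatic desymmetrisation.

Step 2
Reactants: 2 (3R)-3-hydroxy-2,2-dimethylcyclopentan-1-one
Product: 3 (3R)-2,2-dimethyl-3-[(triethylsilyl)oxy]cyclopentan-1-one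
Conditions: Et3SiCl, imidazole, DMF, 0 °C to rt
Reagents that add atoms: chlorotriethylsilane CC[Si](Cl)(CC)CC
Why: Standard silylation of a secondary alcohol, which masks the hydroxyl against the Lewis acid, the diazoalkane and the later enolate chemistry and leaves a group that acidic methanol removes in step 7.

Step 3
Reactants: 3 (3R)-2,2-dimethyl-3-[(triethylsilyl)oxy]cyclopentan-1-one
Product: 5 (3R)-2,2,6-trimethyl-3-[(triethylsilyl)oxy]cyclohexan-1-one, via diazonium betaine 4 (not isolated)
Conditions: CH3CHN2 (Et2O solution), Sc(OTf)3 (10 mol %), toluene, −78 to −40 °C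
Reagents that add atoms: diazoethane CC=[N+]=[N-]
Why: The scandium-activated ketone is attacked at C6' by the nucleophilic carbon of diazoethane to give betaine 4, in which the C6'–C4' bond antiperiplanar to the departing N2 migrates to the new carbon C5' (Tiffeneau–Demjanov-type 1,2-shift), enlarging the five-membered ring C6'–C1'–C2'–C3'–C4' to the six-membered ring C1'–C6' and regenerating the carbonyl at C6'. The closest known reaction type is the Lewis acid-promoted homologation of cycloalkanones with non-stabilised diazoalkanes. No ring is closed by cyclisation, the six-membered ring arises by one-carbon ring expansion. The C2' stereocenter lies outside the reacting bonds and cannot epimerise because C1' is quaternary, while the new C5' center is uncontrolled and is erased in step 4. The step needs migration of C4' instead of C1' and a single insertion: the betaine rotamer that keeps the C5' methyl away from the quaternary, oxygen-flanked C1' places N2 anti to C4', the 2,2,6-trisubstituted cyclohexanone formed is far more hindered than the cyclopentanone so a second insertion should be slow, and the Lewis acid disfavours epoxide formation.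

Step 4
Reactants: 5 (3R)-2,2,6-trimethyl-3-[(triethylsilyl)oxy]cyclohexan-1-one
Product: 7 (5R)-2,6,6-trimethyl-5-[(triethylsilyl)oxy]cyclohex-1-en-1-yl trifluoromethanesulfonate, via potassium enolate 6 (not isolated)
Conditions: KN(SiMe3)2, THF, −78 °C; then PhNTf2, −78 °C to rt
Reagents that add atoms: N-phenylbis(trifluoromethanesulfonimide) FC(F)(F)S(=O)(=O)N(c1ccccc1)S(=O)(=O)C(F)(F)F
Why: Deprotonation can only occur at C5' because C1' is quaternary, and O-sulfonylation of the enolate should give the tetrasubstituted enol triflate with the C5'=C6' double bond in place and the C5' stereocenter erased.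

Step 5
Reactants: 8 (2E)-3-methylpent-2-en-4-yn-1-ol
Product: 9 (2E,4E)-3-methyl-5-(tributylstannyl)penta-2,4-dien-1-ol
Conditions: Bu3SnH, Pd2(dba)3 (cat.), Cy3P·HBF4 (cat.), iPr2NEt (cat.), CH2Cl2, 0 °C
Reagents that add atoms: tributyltin hydride CCCC[SnH](CCCC)CCCC
Why: Palladium-catalysed syn-hydrostannation of the terminal alkyne with a bulky phosphine places tin on the terminal carbon and hydrogen cis to it, which should give the 4E dienylstannane with the 2E double bond untouched.

Step 6
Reactants: 7 (5R)-2,6,6-trimethyl-5-[(triethylsilyl)oxy]cyclohex-1-en-1-yl trifluoromethanesulfonate + 9 (2E,4E)-3-methyl-5-(tributylstannyl)penta-2,4-dien-1-ol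
Product: 10 (2E,4E)-3-methyl-5-{(5R)-2,6,6-trimethyl-5-[(triethylsilyl)oxy]cyclohex-1-en-1-yl}penta-2,4-dien-1-ol
Conditions: Pd2(dba)3 (5 mol %), AsPh3 (40 mol %), NMP, 60 °C
Reagents that add atoms: none
Why: Stille coupling of a hindered cyclohexenyl triflate with an alkenylstannane proceeds with retention of both alkene geometries when the weakly donating AsPh3 in NMP speeds up transmetalation, and it tolerates the free allylic alcohol and the silyl ether.

Step 7
Reactants: 10 (2E,4E)-3-methyl-5-{(5R)-2,6,6-trimethyl-5-[(triethylsilyl)oxy]cyclohex-1-en-1-yl}penta-2,4-dien-1-ol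
Product: 12 {(2E,4E)-5-[(5R)-5-hydroxy-2,6,6-trimethylcyclohex-1-en-1-yl]-3-methylpenta-2,4-dien-1-yl}triphenylphosphonium bromide, via silylated phosphonium bromide 11 (not isolated)
Conditions: PPh3·HBr, MeOH, 0 °C to rt
Reagents that add atoms: triphenylphosphine hydrobromide [Br-].c1ccc(cc1)[PH+](c1ccccc1)c1ccccc1
Why: The acid ionises the primary allylic alcohol to a delocalised polyenyl cation that triphenylphosphine captures reversibly at the unhindered terminus C11' (SN1-type phosphonium salt formation), while the acidic methanol removes the triethylsilyl group and C2' is not involved.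

Step 8
Reactants: 1 2,2-dimethylcyclopentane-1,3-dione
Product: 13 (3S)-3-hydroxy-2,2-dimethylcyclopentan-1-one
Conditions: (S)-selective ketoreductase, NADP+ (cat.), iPrOH, phosphate buffer pH 7, 30 °C
Reagents that add atoms: none
Why: The same enzymatic desymmetrisation with an enzyme of opposite facial preference should give the enantiomeric hydroxy ketone, whose carbinol carbon becomes C2 of the dihydroxy ring.

Step 9
Reactants: 13 (3S)-3-hydroxy-2,2-dimethylcyclopentan-1-one
Product: 16 (4S)-4-hydroxy-5,5-dimethylcyclopent-2-en-1-one, via bis-silyl enol ether 14 (not isolated), via silyloxy enone 15 (not isolated)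
Conditions: TMSOTf, Et3N, CH2Cl2, 0 °C; then Pd(OAc)2 (10 mol %), O2, DMSO, rt; then citric acid, MeOH
Reagents that add atoms: none
Why: Saegusa–Ito dehydrogenation, in which double silylation gives the only possible silyl enol ether (C1 is quaternary), palladation at C4 and β-hydride elimination from C3 give the enone, and mild acidic methanolysis frees the hydroxyl without touching the stereocenter.

Step 10
Reactants: 16 (4S)-4-hydroxy-5,5-dimethylcyclopent-2-en-1-one
Product: 18 cyclohexylmethylidene acetal of (3R,4S)-3,4-dihydroxy-2,2-dimethylcyclopentan-1-one, via hemiacetal 17 (not isolated)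
Conditions: cyclohexanecarbaldehyde, 1-[3,5-bis(trifluoromethyl)phenyl]-3-[(1R,2R)-2-(dimethylamino)cyclohexyl]thiourea (10 mol %), toluene, rt
Reagents that add atoms: cyclohexanecarbaldehyde O=CC1CCCCC1
Why: Hemiacetal formation at the C2 hydroxyl followed by intramolecular oxa-Michael addition (5-exo-trig) of the hemiacetal oxygen to C3 can deliver that oxygen only to the face that carries the C2 oxygen, so the temporary tether should set C3 (S) cis to C2 and leave the cis-diol already protected as a dioxolane.

Step 11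
Reactants: 18 cyclohexylmethylidene acetal of (3R,4S)-3,4-dihydroxy-2,2-dimethylcyclopentan-1-one
Product: 20 cyclohexylmethylidene acetal of (3R,4S)-3,4-dihydroxy-2,2,6-trimethylcyclohexan-1-one, via diazonium betaine 19 (not isolated)
Conditions: CH3CHN2 (Et2O solution), Sc(OTf)3 (10 mol %), toluene, −78 to −40 °C
Reagents that add atoms: diazoethane CC=[N+]=[N-]
Why: The same Lewis acid-promoted diazoethane homologation as in step 3, in which the CH2 carbon C4 should migrate in preference to the quaternary C1 and insert C5 with its methyl group, after which the C3 oxygen is γ to the carbonyl and no longer prone to β-elimination.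

Step 12
Reactants: 20 cyclohexylmethylidene acetal of (3R,4S)-3,4-dihydroxy-2,2,6-trimethylcyclohexan-1-one
Product: 22 cyclohexylmethylidene acetal of (4S,5R)-4,5-dihydroxy-2,6,6-trimethylcyclohex-1-en-1-yl trifluoromethanesulfonate, via potassium enolate 21 (not isolated)
Conditions: KN(SiMe3)2, THF, −78 °C; then PhNTf2, −78 °C to rt
Reagents that add atoms: N-phenylbis(trifluoromethanesulfonimide) FC(F)(F)S(=O)(=O)N(c1ccccc1)S(=O)(=O)C(F)(F)F
Why: As in step 4, the only enolisable position is C5, so O-sulfonylation of the enolate should fix the C5=C6 double bond and remove the C5 stereocenter.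

Step 13
Reactants: 22 cyclohexylmethylidene acetal of (4S,5R)-4,5-dihydroxy-2,6,6-trimethylcyclohex-1-en-1-yl trifluoromethanesulfonate + 9 (2E,4E)-3-methyl-5-(tributylstannyl)penta-2,4-dien-1-ol
Product: 23 cyclohexylmethylidene acetal of (2E,4E)-5-[(4S,5R)-4,5-dihydroxy-2,6,6-trimethylcyclohex-1-en-1-yl]-3-methylpenta-2,4-dien-1-ol
Conditions: Pd2(dba)3 (5 mol %), AsPh3 (40 mol %), NMP, 60 °C
Reagents that add atoms: none
Why: The same Stille coupling as in step 6, with retention of alkene geometry and no effect on the acetal or the two carbinol centers.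

Step 14
Reactants: 23 cyclohexylmethylidene acetal of (2E,4E)-5-[(4S,5R)-4,5-dihydroxy-2,6,6-trimethylcyclohex-1-en-1-yl]-3-methylpenta-2,4-dien-1-ol
Product: 25 {(2E,4E)-5-[(4S,5R)-4,5-dihydroxy-2,6,6-trimethylcyclohex-1-en-1-yl]-3-methylpenta-2,4-dien-1-yl}triphenylphosphonium bromide, via acetal phosphonium bromide 24 (not isolated)
Conditions: PPh3·HBr, MeOH, rt; then aq. HBr (cat.), 40 °C
Reagents that add atoms: triphenylphosphine hydrobromide [Br-].c1ccc(cc1)[PH+](c1ccccc1)c1ccccc1
Why: SN1-type phosphonium salt formation at C11 as in step 7, followed by acid-catalysed transacetalisation with methanol, which the robust phosphonium salt tolerates and which should release the cis-diol without touching the C–O bonds of C2 and C3.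

Step 15
Reactants: 12 {(2E,4E)-5-[(5R)-5-hydroxy-2,6,6-trimethylcyclohex-1-en-1-yl]-3-methylpenta-2,4-dien-1-yl}triphenylphosphonium bromide + 26 (2E,4E,6E)-2,7-dimethylocta-2,4,6-trienedial
Product: 29 (2E,4E,6E,8E,10E,12E)-13-[(5R)-5-hydroxy-2,6,6-trimethylcyclohex-1-en-1-yl]-2,7,11-trimethyltrideca-2,4,6,8,10,12-hexaenal, via ylide 27 (not isolated), via 8Z isomer 28 (not isolated)
Conditions: 26 (3 equiv), NaOMe, MeOH/CH2Cl2, 0 °C to rt; then n-heptane, reflux
Reagents that add atoms: none
Why: Wittig olefination in which the ylide is generated in the presence of an excess of the symmetrical dialdehyde so that mono-olefination should dominate, the new C11'=C12' bond forming as an E/Z mixture that equilibrates thermally to the all-E isomer.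

Step 16
Reactants: 29 (2E,4E,6E,8E,10E,12E)-13-[(5R)-5-hydroxy-2,6,6-trimethylcyclohex-1-en-1-yl]-2,7,11-trimethyltrideca-2,4,6,8,10,12-hexaenal + 25 {(2E,4E)-5-[(4S,5R)-4,5-dihydroxy-2,6,6-trimethylcyclohex-1-en-1-yl]-3-methylpenta-2,4-dien-1-yl}triphenylphosphonium bromide
Product: 32 (all-E)-(2R,3S,2'R)-β,β-carotene-2,3,2'-triol, via ylide 30 (not isolated), via 11Z isomer 31 (not isolated)
Conditions: NaOMe, MeOH/CH2Cl2, rt; then n-heptane/EtOH, reflux
Reagents that add atoms: none
Why: A second Wittig olefination joins the halves at C11=C12 with the free hydroxyl groups tolerated under methoxide conditions, and thermal isomerisation of the 11Z isomer should give the all-E carotenoid without touching the three carbinol stereocenters.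

Compound list

1 | 2,2-dimethylcyclopentane-1,3-dione | CC1(C)C(=O)CCC1=O | starting material
2 | (3R)-3-hydroxy-2,2-dimethylcyclopentan-1-one | CC1(C)[C@H](O)CCC1=O | intermediate
3 | (3R)-2,2-dimethyl-3-[(triethylsilyl)oxy]cyclopentan-1-one | CC1(C)[C@H](O[Si](CC)(CC)CC)CCC1=O | intermediate
4 | (3R)-1-(1-diazonioethyl)-2,2-dimethyl-3-[(triethylsilyl)oxy]cyclopentan-1-olate (scandium-bound betaine, other centers undefined) | CC1(C)[C@H](O[Si](CC)(CC)CC)CCC1([O-])C(C)[N+]#N | intermediate
5 | (3R)-2,2,6-trimethyl-3-[(triethylsilyl)oxy]cyclohexan-1-one (both C6 epimers) | CC1(C)[C@H](O[Si](CC)(CC)CC)CCC(C)C1=O | intermediate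
6 | potassium (5R)-2,6,6-trimethyl-5-[(triethylsilyl)oxy]cyclohex-1-en-1-olate | CC1=C([O-])C(C)(C)[C@H](O[Si](CC)(CC)CC)CC1.[K+] | intermediate
7 | (5R)-2,6,6-trimethyl-5-[(triethylsilyl)oxy]cyclohex-1-en-1-yl trifluoromethanesulfonate | CC1=C(OS(=O)(=O)C(F)(F)F)C(C)(C)[C@H](O[Si](CC)(CC)CC)CC1 | intermediate
8 | (2E)-3-methylpent-2-en-4-yn-1-ol | C#C/C(C)=C/CO | starting material
9 | (2E,4E)-3-methyl-5-(tributylstannyl)penta-2,4-dien-1-ol | CCCC[Sn](CCCC)(CCCC)/C=C/C(C)=C/CO | intermediate
10 | (2E,4E)-3-methyl-5-{(5R)-2,6,6-trimethyl-5-[(triethylsilyl)oxy]cyclohex-1-en-1-yl}penta-2,4-dien-1-ol | CC1=C(/C=C/C(C)=C/CO)C(C)(C)[C@H](O[Si](CC)(CC)CC)CC1 | intermediate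
11 | [(2E,4E)-3-methyl-5-{(5R)-2,6,6-trimethyl-5-[(triethylsilyl)oxy]cyclohex-1-en-1-yl}penta-2,4-dien-1-yl]triphenylphosphonium bromide | CC1=C(/C=C/C(C)=C/C[P+](c2ccccc2)(c2ccccc2)c2ccccc2)C(C)(C)[C@H](O[Si](CC)(CC)CC)CC1.[Br-] | intermediate
12 | {(2E,4E)-5-[(5R)-5-hydroxy-2,6,6-trimethylcyclohex-1-en-1-yl]-3-methylpenta-2,4-dien-1-yl}triphenylphosphonium bromide | CC1=C(/C=C/C(C)=C/C[P+](c2ccccc2)(c2ccccc2)c2ccccc2)C(C)(C)[C@H](O)CC1.[Br-] | intermediate
13 | (3S)-3-hydroxy-2,2-dimethylcyclopentan-1-one | CC1(C)[C@@H](O)CCC1=O | intermediate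
14 | (4S)-5,5-dimethyl-1,4-bis[(trimethylsilyl)oxy]cyclopent-1-ene | CC1(C)[C@@H](O[Si](C)(C)C)CC=C1O[Si](C)(C)C | intermediate
15 | (4S)-5,5-dimethyl-4-[(trimethylsilyl)oxy]cyclopent-2-en-1-one | CC1(C)[C@@H](O[Si](C)(C)C)C=CC1=O | intermediate
16 | (4S)-4-hydroxy-5,5-dimethylcyclopent-2-en-1-one | CC1(C)[C@@H](O)C=CC1=O | intermediate
17 | (4S)-4-[cyclohexyl(hydroxy)methoxy]-5,5-dimethylcyclopent-2-en-1-one (hemiacetal, both epimers) | CC1(C)[C@@H](OC(O)C2CCCCC2)C=CC1=O | intermediate
18 | cyclohexylmethylidene acetal of (3R,4S)-3,4-dihydroxy-2,2-dimethylcyclopentan-1-one (cis-fused 2-cyclohexyl-1,3-dioxolane, both acetal epimers) | O=C1C[C@@H]2OC(C3CCCCC3)O[C@@H]2C1(C)C | intermediate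
19 | diazonium betaine from 18 and diazoethane (1-(1-diazonioethyl) alkoxide, scandium-bound, new centers undefined) | [O-]C1(C(C)[N+]#N)C[C@@H]2OC(C3CCCCC3)O[C@@H]2C1(C)C | intermediate
20 | cyclohexylmethylidene acetal of (3R,4S)-3,4-dihydroxy-2,2,6-trimethylcyclohexan-1-one (both C6 epimers) | O=C1C(C)C[C@@H]2OC(C3CCCCC3)O[C@@H]2C1(C)C | intermediate
21 | potassium enolate of 20 (enolate double bond between the carbonyl carbon and the methyl-bearing carbon) | [O-]C1=C(C)C[C@@H]2OC(C3CCCCC3)O[C@@H]2C1(C)C.[K+] | intermediate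
22 | cyclohexylmethylidene acetal of (4S,5R)-4,5-dihydroxy-2,6,6-trimethylcyclohex-1-en-1-yl trifluoromethanesulfonate | O=S(=O)(OC1=C(C)C[C@@H]2OC(C3CCCCC3)O[C@@H]2C1(C)C)C(F)(F)F | intermediate
23 | cyclohexylmethylidene acetal of (2E,4E)-5-[(4S,5R)-4,5-dihydroxy-2,6,6-trimethylcyclohex-1-en-1-yl]-3-methylpenta-2,4-dien-1-ol | OC/C=C(C)/C=C/C1=C(C)C[C@@H]2OC(C3CCCCC3)O[C@@H]2C1(C)C | intermediate
24 | triphenylphosphonium bromide of 23 (phosphorus at C1 of the pentadienyl chain, acetal intact) | [Br-].C(/C=C(C)/C=C/C1=C(C)C[C@@H]2OC(C3CCCCC3)O[C@@H]2C1(C)C)[P+](c1ccccc1)(c1ccccc1)c1ccccc1 | intermediate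
25 | {(2E,4E)-5-[(4S,5R)-4,5-dihydroxy-2,6,6-trimethylcyclohex-1-en-1-yl]-3-methylpenta-2,4-dien-1-yl}triphenylphosphonium bromide | [Br-].c1ccccc1[P+](c1ccccc1)(c1ccccc1)C/C=C(C)/C=C/C1=C(C)C[C@H](O)[C@H](O)C1(C)C | intermediate
26 | (2E,4E,6E)-2,7-dimethylocta-2,4,6-trienedial | O=C/C(C)=C/C=C/C=C(C)/C=O | starting material
27 | ylide of 12 (triphenylphosphonium ylide, carbanion at C1 of the pentadienyl chain) | CC1=C(/C=C/C(C)=C/[CH-][P+](c2ccccc2)(c2ccccc2)c2ccccc2)C(C)(C)[C@H](O)CC1 | intermediate
28 | (2E,4E,6E,8Z,10E,12E)-13-[(5R)-5-hydroxy-2,6,6-trimethylcyclohex-1-en-1-yl]-2,7,11-trimethyltrideca-2,4,6,8,10,12-hexaenal | CC1=C(/C=C/C(C)=C/C=C\C(C)=C\C=C\C=C(C)\C=O)C(C)(C)[C@H](O)CC1 | intermediate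
29 | (2E,4E,6E,8E,10E,12E)-13-[(5R)-5-hydroxy-2,6,6-trimethylcyclohex-1-en-1-yl]-2,7,11-trimethyltrideca-2,4,6,8,10,12-hexaenal | CC1=C(/C=C/C(C)=C/C=C/C(C)=C/C=C/C=C(C)/C=O)C(C)(C)[C@H](O)CC1 | intermediate
30 | ylide of 25 (triphenylphosphonium ylide, carbanion at C1 of the pentadienyl chain) | c1ccccc1[P+](c1ccccc1)(c1ccccc1)[CH-]/C=C(C)/C=C/C1=C(C)C[C@H](O)[C@H](O)C1(C)C | intermediate
31 | (11Z)-(2R,3S,2'R)-β,β-carotene-2,3,2'-triol | CC1=C(/C=C/C(C)=C/C=C/C(C)=C/C=C/C=C(C)/C=C\C=C(C)\C=C\C2=C(C)C[C@H](O)[C@H](O)C2(C)C)C(C)(C)[C@H](O)CC1 | intermediate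
32 | (all-E)-(2R,3S,2'R)-β,β-carotene-2,3,2'-triol | CC1=C(/C=C/C(C)=C/C=C/C(C)=C/C=C/C=C(C)/C=C/C=C(C)/C=C/C2=C(C)C[C@H](O)[C@H](O)C2(C)C)C(C)(C)[C@H](O)CC1 | target

Total step count: 16.
Longest linear sequence: 8 steps (steps 8, 9, 10, 11, 12, 13, 14, 16; the sequence 1, 2, 3, 4, 6, 7, 15, 16 is equally long).

Steps most likely to fail

Step 3 (and its repeat, step 11). The quaternary carbon could migrate in competition with the CH2 carbon, the betaine could close to an epoxide, or a second insertion could follow. The fallback sets out from 3 and fixes the site of insertion through the only possible enol ether. TMSOTf and Et3N should give the trimethylsilyl enol ether F1. Simmons–Smith cyclopropanation (Et2Zn, CH2I2) should give the siloxybicyclo[3.1.0]hexane F2. FeCl3 in DMF followed by NaOAc in MeOH (oxidative opening of the internal cyclopropane bond, then loss of HCl) should give the ring-expanded cyclohexenone F3. Conjugate reduction with LiB(sBu)3H and trapping of the resulting enolate with MeI comes back to the route at 5.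

Step 10. The oxa-Michael addition is reversible, and deprotonation at the γ-carbon C2 would erode the configuration or isomerise the hydroxy enone towards the 1,3-dione. The fallback sets out from 16 and uses a boron tether under near-neutral conditions. Phenylboronic acid with a catalytic tertiary amine should form the boronic hemiester, whose B–OH oxygen adds to C3 from the face of the C2 oxygen to give the cis-fused cyclic phenylboronate F4. Oxidative work-up (H2O2, NaHCO3) should free the cis-diol F5. Acetalisation with cyclohexanecarbaldehyde dimethyl acetal and PPTS comes back to the route at 18.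

Step 6 (and its repeat, step 13). Transmetalation at the triflate, flanked by a gem-dimethyl and a methyl group, may be slow, so that protodestannylation or homocoupling of the stannane takes over. The fallback sets out from 7 and builds the chain in two smaller pieces. A Heck reaction with but-3-en-2-one (Pd(OAc)2, PPh3, Et3N, DMF, 70 °C) should give the silylated 2-hydroxy-β-ionone F6. Vinylmagnesium bromide in THF should give the tertiary bis-allylic alcohol F7. PPh3·HBr in MeOH then ionises F7, delivers phosphorus to the chain terminus with allylic transposition, removes the silyl group, and comes back to the route at 12.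

Further compounds

F1 | step 3 | triethyl{[(1R)-2,2-dimethyl-3-[(trimethylsilyl)oxy]cyclopent-3-en-1-yl]oxy}silane | CC1(C)[C@H](O[Si](CC)(CC)CC)CC=C1O[Si](C)(C)C
F2 | step 3 | (3R)-2,2-dimethyl-3-[(triethylsilyl)oxy]-1-[(trimethylsilyl)oxy]bicyclo[3.1.0]hexane (bridgehead centers undefined) | CC1(C)[C@H](O[Si](CC)(CC)CC)CC2CC12O[Si](C)(C)C
F3 | step 3 | (5R)-6,6-dimethyl-5-[(triethylsilyl)oxy]cyclohex-2-en-1-one | CC1(C)[C@H](O[Si](CC)(CC)CC)CC=CC1=O
F4 | step 10 | cyclic phenylboronate of (3R,4S)-3,4-dihydroxy-2,2-dimethylcyclopentan-1-one | O=C1C[C@@H]2OB(c3ccccc3)O[C@@H]2C1(C)C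
F5 | step 10 | (3R,4S)-3,4-dihydroxy-2,2-dimethylcyclopentan-1-one | O=C1C[C@H](O)[C@H](O)C1(C)C
F6 | step 6 | (3E)-4-{(5R)-2,6,6-trimethyl-5-[(triethylsilyl)oxy]cyclohex-1-en-1-yl}but-3-en-2-one | CC1=C(/C=C/C(C)=O)C(C)(C)[C@H](O[Si](CC)(CC)CC)CC1
F7 | step 6 | (1E)-3-methyl-1-{(5R)-2,6,6-trimethyl-5-[(triethylsilyl)oxy]cyclohex-1-en-1-yl}penta-1,4-dien-3-ol (carbinol center undefined) | CC1=C(/C=C/C(C)(O)C=C)C(C)(C)[C@H](O[Si](CC)(CC)CC)CC1
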